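**Plan**

1. Retrosynthesis: remove the C11 carbonyl (allylic C–H oxidation) and the two esters, take the C3 and C5 oxygens back to a cage enone C3(=O)–C4=C5, then cut the zero-atom bridge C2–C8 of the tricyclo[5.4.0.0^{2,8}]undecane. This leaves a cis-fused cyclohexene/cycloheptadienone, the bicycle from which this bond is thought to arise in the biogenesis of the skeleton, here with inverted polarity. Excising C2 (ring contraction) gives a Diels–Alder adduct of isoprene and 4,4-dimethylcyclohexa-2,5-dienone.
2. Forward ring order: cyclohexene (Diels–Alder) → seven-membered ring (diazoacetate ring expansion, then the C2 methyl) → cyclobutane C1–C2–C8–C7 and with it the second six-membered ring (enolate alkylation) → oxygen at C5, then C3, then C11.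
3. Enabling feature: the quaternary cyclobutane carbon C2 is α to the C3 oxygen, and its partner C8 is allylic to C9=C10 and 1,3 to C2 across the cis ring fusion C1–C7. With C3 as the carbonyl of a cycloheptadienone (C4=C5, quaternary C6), C2–H is the only acidic hydrogen, so one enolate can displace an allylic leaving group at C8.
4. Stereochemistry: C1/C7 (cis, absolute) from an enantioselective Diels–Alder reaction; C2 and C8 from the geometry of the intramolecular SN2 (inversion at C8); C5 from a ligand-controlled copper–boryl addition; C3 from 1,3-anti hydride transfer in an Evans–Tishchenko reaction that also installs the C5 ester.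

Key step: step 8

Locants: C1–C11 in the text are those of the target, 2,6,6,9-tetramethyltricyclo[5.4.0.0^{2,8}]undecane numbering (C1 bridgehead next to the ketone, C2 quaternary C–CH3, C3 CH–O isovalerate, C4 CH2, C5 CH–O senecioate, C6 C(CH3)2, C7 CH, C8 bridgehead, C9 =C(CH3), C10 =CH, C11 C=O). They are used for the bicyclic precursors as well, whose systematic names carry their own numbering.

Remark: the C2 epimers (and keto/enol forms) of 6–10 converge in step 8 and are carried as mixtures. The sense of induction of the chiral catalyst in step 9 is assigned from the accepted models and would be confirmed on the first batch, while that in step 2 is left to the same check; both antipodes of each catalyst are available.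

Step 1
Reactants: 1 4,4-dimethylcyclohex-2-en-1-one
Product: 2 4,4-dimethylcyclohexa-2,5-dien-1-one
Conditions: DDQ, dioxane, reflux
Reagents that add atoms: none
Why: Quinone dehydrogenation of the enolisable ketone introduces the second double bond, and the gem-dimethyl carbon blocks aromatisation, so the cross-conjugated dienone should be the end point.

Step 2
Reactants: 2 4,4-dimethylcyclohexa-2,5-dien-1-one; 3 isoprene
Product: 4 (4aS,8aR)-4,4,6-trimethyl-4a,5,8,8a-tetrahydronaphthalen-1(4H)-one
Conditions: oxazaborolidinium triflimide generated from α,α-diphenylprolinol, tri-o-tolylboroxine and Tf2NH (20 mol %, catalyst enantiomer as required for 4), isoprene (5 equiv), CH2Cl2, −78 → −20 °C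
Reagents that add atoms: none
Why: Lewis-acid-catalysed Diels–Alder reaction in which the two double bonds of 2 are equivalent, the diene terminus next to the methyl-bearing carbon bonds to the β-carbon C7 (para rule, so C9–CH3 lies next to C8), suprafacial addition gives the cis fusion C1/C7, and the chiral boron cation selects one enantiotopic face, which fixes the absolute configuration of the later cage.

Step 3
Reactants: 4 (4aS,8aR)-4,4,6-trimethyl-4a,5,8,8a-tetrahydronaphthalen-1(4H)-one; 5 ethyl diazoacetate
Product: 6 ethyl (4aR,9aS)-2,9,9-trimethyl-6-oxo-4,4a,5,6,9,9a-hexahydro-1H-benzo[7]annulene-5-carboxylate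
Conditions: BF3·OEt2, Et2O, 0 → 20 °C
Reagents that add atoms: none
Why: Lewis-acid-promoted diazoacetate homologation (Tiffeneau–Demjanov-type 1,2-shift with loss of N2) in which, for a conjugated ketone, the saturated α-carbon C1 should migrate with retention and the vinyl carbon should not, so the new carbon C2 enters between C3 and C1 and the enolised β-keto ester product does not react further.

Step 4
Reactants: 6 ethyl (4aR,9aS)-2,9,9-trimethyl-6-oxo-4,4a,5,6,9,9a-hexahydro-1H-benzo[7]annulene-5-carboxylate
Product: 7 ethyl (4aR,9aS)-2,5,9,9-tetramethyl-6-oxo-4,4a,5,6,9,9a-hexahydro-1H-benzo[7]annulene-5-carboxylate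
Conditions: MeI, K2CO3, acetone, 45 °C
Reagents that add atoms: iodomethane, CI
Why: C-Alkylation of the β-keto ester enolate (the only acidic site) installs the C2 methyl group, and the configuration created at C2 is irrelevant because this centre is planarised again in step 8.

Step 5
Reactants: 7 ethyl (4aR,9aS)-2,5,9,9-tetramethyl-6-oxo-4,4a,5,6,9,9a-hexahydro-1H-benzo[7]annulene-5-carboxylate
Product: 8 (4aR,9aS)-2,5,9,9-tetramethyl-1,4,4a,5,9,9a-hexahydro-6H-benzo[7]annulen-6-one
Conditions: LiCl, H2O, DMSO, 150 °C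
Reagents that add atoms: none
Why: Krapcho dealkoxycarbonylation under neutral conditions removes the ester without the retro-Claisen opening that hydroxide would risk on a non-enolisable β-keto ester, and leaves C2–H as the only enolisable position (C4 is vinylic, C6 quaternary).

Step 6
Reactants: 8 (4aR,9aS)-2,5,9,9-tetramethyl-1,4,4a,5,9,9a-hexahydro-6H-benzo[7]annulen-6-one
Product: 9 (1S,4aR,9aS)-1-hydroxy-2,5,9,9-tetramethyl-1,4,4a,5,9,9a-hexahydro-6H-benzo[7]annulen-6-one
Conditions: SeO2 (0.5 equiv), t-BuOOH, CH2Cl2, 20 °C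
Reagents that add atoms: tert-butyl hydroperoxide, CC(C)(C)OO
Why: SeO2 allylic hydroxylation (ene reaction, then [2,3]-sigmatropic shift) should oxidise the trisubstituted alkene at the ring CH2 on its more substituted end (C8, next to C9–CH3), return the double bond to C9=C10, and deliver oxygen suprafacially to the face away from C6 and the C1–C2 bond, giving the C8 alcohol trans to C6.

Step 7
Reactants: 9 (1S,4aR,9aS)-1-hydroxy-2,5,9,9-tetramethyl-1,4,4a,5,9,9a-hexahydro-6H-benzo[7]annulen-6-one
Product: 10 (1S,4aR,9aS)-2,5,9,9-tetramethyl-6-oxo-4,4a,5,6,9,9a-hexahydro-1H-benzo[7]annulen-1-yl methanesulfonate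
Conditions: MsCl, Et3N, CH2Cl2, −20 °C; used at once without purification
Reagents that add atoms: methanesulfonyl chloride, CS(Cl)(=O)=O
Why: Sulfonylation with retention (via sulfene) turns the hindered allylic alcohol into a leaving group on the face opposite C2, and immediate use should avoid allylic ionisation.

Step 8
Reactants: 10 (1S,4aR,9aS)-2,5,9,9-tetramethyl-6-oxo-4,4a,5,6,9,9a-hexahydro-1H-benzo[7]annulen-1-yl methanesulfonate
Product: 12 (1R,2S,7R,8R)-2,6,6,9-tetramethyltricyclo[5.4.0.0^{2,8}]undeca-4,9-dien-3-one, via potassium dienolate 11 (not isolated)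
Conditions: KN(SiMe3)2 (1.1 equiv), THF, −78 → 0 °C
Reagents that add atoms: none
Why: KN(SiMe3)2 removes the only acidic hydrogen (C2–H; C4 is vinylic, C6 quaternary) to give the cross-conjugated dienolate 11, whose carbon C2 displaces the allylic mesylate at C8 with inversion (intramolecular SN2). The closest known reaction type is the base-mediated keto-sulfonate cyclisation used to build bicyclo[3.1.1]heptanones of the pinane family. The step closes the cyclobutane C1–C2–C8–C7 in a 4-exo-tet mode and with it the second six-membered ring C1–C2–C8–C9–C10–C11, turning the fused bicycle into the bridged tricycle. C2 becomes quaternary with its methyl over the C9–C11 bridge because the enolate carbon, held in the seven-membered ring through C1, can reach C8 only on the face on which the cis ring fusion places it, and C8 is set by inversion of the sulfonate that step 6 placed on the opposite face. The step needs C- over O-alkylation, SN2 over SN2′ and substitution over elimination: the enolate oxygen is trans to C1 on the endocyclic enolate double bond and cannot reach C8, attack at C10 would need the unusual anti SN2′ geometry, and in the reactive half-chair (C2 axial) the pseudo-equatorial mesylate is gauche to H7, which disfavours anti elimination.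

Step 9
Reactants: 12 (1R,2S,7R,8R)-2,6,6,9-tetramethyltricyclo[5.4.0.0^{2,8}]undeca-4,9-dien-3-one
Product: 14 (1R,2S,5R,7R,8R)-5-hydroxy-2,6,6,9-tetramethyltricyclo[5.4.0.0^{2,8}]undec-9-en-3-one, via β-boryl ketone 13 (not isolated)
Conditions: CuCl (5 mol %), (R,R)-2,3-bis(tert-butylmethylphosphino)quinoxaline (6 mol %), NaOt-Bu (10 mol %), B2pin2, MeOH, THF, 20 °C; then NaBO3·4H2O, THF–H2O, 20 °C
Reagents that add atoms: bis(pinacolato)diboron, CC1(C)OB(OC1(C)C)B1OC(C)(C)C(C)(C)O1; sodium perborate, [Na+].[Na+].O[B-]1(O)OO[B-](O)(O)OO1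
Why: Copper–boryl conjugate addition to the only enone (the C9=C10 alkene is inert) followed by stereoretentive C–B oxidation gives the β-hydroxy ketone, and because the enone lies in the local mirror plane of the cage (the C1 and C8 sides differ only remotely) the substrate has no facial bias, so the chiral bisphosphine should set C5 as (R).

Step 10
Reactants: 14 (1R,2S,5R,7R,8R)-5-hydroxy-2,6,6,9-tetramethyltricyclo[5.4.0.0^{2,8}]undec-9-en-3-one; 15 3-methylbut-2-enal
Product: 16 (1R,2S,3R,5R,7R,8R)-3-hydroxy-2,6,6,9-tetramethyltricyclo[5.4.0.0^{2,8}]undec-9-en-5-yl 3-methylbut-2-enoate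
Conditions: SmI2 (30 mol %), 15 (5 equiv), THF, −10 °C, dark
Reagents that add atoms: none
Why: Evans–Tishchenko reduction in which the C5 hydroxyl forms a samarium-bound hemiacetal with the aldehyde and passes its hydride to the C3 carbonyl through a six-membered transition state, so that hydrogen arrives cis to the C5 oxygen, the new C3 hydroxyl is trans (1,3-anti), and the aldehyde ends as the C5 3-methylbut-2-enoate.

Step 11
Reactants: 16 (1R,2S,3R,5R,7R,8R)-3-hydroxy-2,6,6,9-tetramethyltricyclo[5.4.0.0^{2,8}]undec-9-en-5-yl 3-methylbut-2-enoate; 17 3-methylbutanoyl chloride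
Product: 18 (1R,2S,3R,5R,7R,8R)-2,6,6,9-tetramethyl-3-(3-methylbutanoyloxy)tricyclo[5.4.0.0^{2,8}]undec-9-en-5-yl 3-methylbut-2-enoate
Conditions: pyridine, DMAP (10 mol %), CH2Cl2, 0 → 20 °C
Reagents that add atoms: none
Why: Nucleophile-catalysed acylation of the remaining hindered secondary alcohol, run directly after step 10 so that 1,3-acyl migration cannot exchange the two ester positions.

Step 12
Reactants: 18 (1R,2S,3R,5R,7R,8R)-2,6,6,9-tetramethyl-3-(3-methylbutanoyloxy)tricyclo[5.4.0.0^{2,8}]undec-9-en-5-yl 3-methylbut-2-enoate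
Product: 19 (1R,2R,3R,5R,7S,8R)-2,6,6,9-tetramethyl-3-(3-methylbutanoyloxy)-11-oxotricyclo[5.4.0.0^{2,8}]undec-9-en-5-yl 3-methylbut-2-enoate (CNP0214473.1)
Conditions: dirhodium tetracaprolactamate Rh2(C6H10NO)4 (1 mol %), t-BuOOH (5 equiv), K2CO3, CH2Cl2, 20 °C
Reagents that add atoms: tert-butyl hydroperoxide, CC(C)(C)OO
Why: Radical allylic C–H oxidation (tert-butylperoxyl chain) should act at C11, the only allylic methylene of the ring alkene (C8 is a bridgehead, the C9 methyl is primary, the senecioate alkene is electron-poor), giving the enone as in the pinene-to-verbenone type of oxidation.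

**Compound list**

1 | 4,4-dimethylcyclohex-2-en-1-one | CC1(C)CCC(=O)C=C1 | starting material
2 | 4,4-dimethylcyclohexa-2,5-dien-1-one | CC1(C)C=CC(=O)C=C1 | intermediate
3 | isoprene (2-methylbuta-1,3-diene) | CC(=C)C=C | starting material
4 | (4aS,8aR)-4,4,6-trimethyl-4a,5,8,8a-tetrahydronaphthalen-1(4H)-one (cis-fused) | C1=CC(=O)[C@@H]2CC=C(C)C[C@@H]2C1(C)C | intermediate
5 | ethyl diazoacetate | CCOC(=O)C=[N+]=[N-] | starting material
6 | ethyl (4aR,9aS)-2,9,9-trimethyl-6-oxo-4,4a,5,6,9,9a-hexahydro-1H-benzo[7]annulene-5-carboxylate (cis-fused, C2 epimers) | C1=CC(=O)C(C(=O)OCC)[C@@H]2CC=C(C)C[C@@H]2C1(C)C | intermediate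
7 | ethyl (4aR,9aS)-2,5,9,9-tetramethyl-6-oxo-4,4a,5,6,9,9a-hexahydro-1H-benzo[7]annulene-5-carboxylate (C2 epimers) | C1=CC(=O)C(C)(C(=O)OCC)[C@@H]2CC=C(C)C[C@@H]2C1(C)C | intermediate
8 | (4aR,9aS)-2,5,9,9-tetramethyl-1,4,4a,5,9,9a-hexahydro-6H-benzo[7]annulen-6-one (C2 epimers) | C1=CC(=O)C(C)[C@@H]2CC=C(C)C[C@@H]2C1(C)C | intermediate
9 | (1S,4aR,9aS)-1-hydroxy-2,5,9,9-tetramethyl-1,4,4a,5,9,9a-hexahydro-6H-benzo[7]annulen-6-one (C8 hydroxyl trans to C6) | C1=CC(=O)C(C)[C@@H]2CC=C(C)[C@@H](O)[C@@H]2C1(C)C | intermediate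
10 | (1S,4aR,9aS)-2,5,9,9-tetramethyl-6-oxo-4,4a,5,6,9,9a-hexahydro-1H-benzo[7]annulen-1-yl methanesulfonate | C1=CC(=O)C(C)[C@@H]2CC=C(C)[C@@H](OS(C)(=O)=O)[C@@H]2C1(C)C | intermediate
11 | potassium dienolate of 10 (C2=C3 enolate) | [K+].[O-]C1=C(C)[C@@H]2CC=C(C)[C@@H](OS(C)(=O)=O)[C@@H]2C(C)(C)C=C1 | intermediate (not isolated)
12 | (1R,2S,7R,8R)-2,6,6,9-tetramethyltricyclo[5.4.0.0^{2,8}]undeca-4,9-dien-3-one | C1=CC(=O)[C@@]2(C)[C@@H]3CC=C(C)[C@H]2[C@@H]3C1(C)C | intermediate
13 | (1R,2S,5R,7R,8R)-2,6,6,9-tetramethyl-5-(4,4,5,5-tetramethyl-1,3,2-dioxaborolan-2-yl)tricyclo[5.4.0.0^{2,8}]undec-9-en-3-one | CC1(C)OB(OC1(C)C)[C@@H]2CC(=O)[C@@]3(C)[C@@H]4CC=C(C)[C@H]3[C@@H]4C2(C)C | intermediate (not isolated)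
14 | (1R,2S,5R,7R,8R)-5-hydroxy-2,6,6,9-tetramethyltricyclo[5.4.0.0^{2,8}]undec-9-en-3-one | O[C@@H]1CC(=O)[C@@]2(C)[C@@H]3CC=C(C)[C@H]2[C@@H]3C1(C)C | intermediate
15 | 3-methylbut-2-enal | CC(C)=CC=O | starting material
16 | (1R,2S,3R,5R,7R,8R)-3-hydroxy-2,6,6,9-tetramethyltricyclo[5.4.0.0^{2,8}]undec-9-en-5-yl 3-methylbut-2-enoate | CC(C)=CC(=O)O[C@@H]1C[C@@H](O)[C@@]2(C)[C@@H]3CC=C(C)[C@H]2[C@@H]3C1(C)C | intermediate
17 | 3-methylbutanoyl chloride | CC(C)CC(Cl)=O | starting material
18 | (1R,2S,3R,5R,7R,8R)-2,6,6,9-tetramethyl-3-(3-methylbutanoyloxy)tricyclo[5.4.0.0^{2,8}]undec-9-en-5-yl 3-methylbut-2-enoate | CC(C)=CC(=O)O[C@@H]1C[C@@H](OC(=O)CC(C)C)[C@@]2(C)[C@@H]3CC=C(C)[C@H]2[C@@H]3C1(C)C | intermediate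
19 | (1R,2R,3R,5R,7S,8R)-2,6,6,9-tetramethyl-3-(3-methylbutanoyloxy)-11-oxotricyclo[5.4.0.0^{2,8}]undec-9-en-5-yl 3-methylbut-2-enoate (CNP0214473.1) | CC(C)=CC(=O)O[C@@H]1C[C@@H](OC(=O)CC(C)C)[C@@]2(C)[C@@H]3C(=O)C=C(C)[C@H]2[C@@H]3C1(C)C | target

Total step count: 12
Longest linear sequence: 12 steps (from 1)

**Steps most likely to fail**

Step 8 (key step). Base-induced loss of the allylic sulfonate (elimination toward the cyclohexadiene, or ionisation with allylic transposition) may outrun the strained four-membered closure at a fully substituted enolate carbon. The fallback replaces the SN2 closure by a palladium π-allyl closure of complementary stereochemistry. It sets out from 9: Mitsunobu esterification with benzoic acid (DIAD, PPh3, THF, 0 °C) inverts C8 and should give (1R,4aR,9aS)-2,5,9,9-tetramethyl-6-oxo-4,4a,5,6,9,9a-hexahydro-1H-benzo[7]annulen-1-yl benzoate F1, with the ester cis to C6. The C2 enolate is then formed with LiN(SiMe3)2 (THF, −78 °C) and Pd(PPh3)4 (5 mol %) is added. Zerovalent palladium ionises the benzoate with inversion, which puts the metal on the face of the ring-fusion hydrogens, and the enolate carbon attacks the allyl terminus C8 anti to the metal (Tsuji–Trost alkylation). This comes back to the route at 12.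

Step 6. Oxygen may be delivered to the wrong face of C8 (ene step through the other half-chair of the cis-fused cyclohexene), or to both faces. The fallback no longer relies on the hydroxylation for the C8 configuration but sets it by SN2 inversion. It sets out from 8, takes the C8-epimeric alcohol (1R,4aR,9aS)-1-hydroxy-2,5,9,9-tetramethyl-1,4,4a,5,9,9a-hexahydro-6H-benzo[7]annulen-6-one F2 that the oxidation would then give, and converts it under Mitsunobu conditions (4-nitrobenzoic acid, DIAD, PPh3, THF) into (1S,4aR,9aS)-2,5,9,9-tetramethyl-6-oxo-4,4a,5,6,9,9a-hexahydro-1H-benzo[7]annulen-1-yl 4-nitrobenzoate F3. Methanolysis (K2CO3, MeOH, 0 °C) returns to the route at 9.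

Step 10. The conjugated aldehyde may form the samarium hemiacetal too slowly at the hindered C5 hydroxyl, so that retro-aldol cleavage or acyl migration competes with hydride transfer. The fallback separates esterification from reduction and sets C3 by reagent control. It sets out from 14: acylation with 3-methylbut-2-enoic anhydride (pyridine, DMAP cat., CH2Cl2, 0 °C) should give (1R,2S,5R,7R,8R)-2,6,6,9-tetramethyl-3-oxotricyclo[5.4.0.0^{2,8}]undec-9-en-5-yl 3-methylbut-2-enoate F4. Corey–Bakshi–Shibata reduction ((S)-2-methyl-oxazaborolidine, catecholborane, toluene, −78 °C), with the quaternary C2 as the large group, should then give the (3R) alcohol. This comes back to the route at 16.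

**Further compounds**

F1 | step 8 | (1R,4aR,9aS)-2,5,9,9-tetramethyl-6-oxo-4,4a,5,6,9,9a-hexahydro-1H-benzo[7]annulen-1-yl benzoate | C1=CC(=O)C(C)[C@@H]2CC=C(C)[C@H](OC(=O)c3ccccc3)[C@@H]2C1(C)C
F2 | step 6 | (1R,4aR,9aS)-1-hydroxy-2,5,9,9-tetramethyl-1,4,4a,5,9,9a-hexahydro-6H-benzo[7]annulen-6-one | C1=CC(=O)C(C)[C@@H]2CC=C(C)[C@H](O)[C@@H]2C1(C)C
F3 | step 6 | (1S,4aR,9aS)-2,5,9,9-tetramethyl-6-oxo-4,4a,5,6,9,9a-hexahydro-1H-benzo[7]annulen-1-yl 4-nitrobenzoate | C1=CC(=O)C(C)[C@@H]2CC=C(C)[C@@H](OC(=O)c3ccc(cc3)[N+](=O)[O-])[C@@H]2C1(C)C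
F4 | step 10 | (1R,2S,5R,7R,8R)-2,6,6,9-tetramethyl-3-oxotricyclo[5.4.0.0^{2,8}]undec-9-en-5-yl 3-methylbut-2-enoate | CC(C)=CC(=O)O[C@@H]1CC(=O)[C@@]2(C)[C@@H]3CC=C(C)[C@H]2[C@@H]3C1(C)C
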